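**Plan**

- Retrosynthetic cuts: the C6 ester and the C6/C9 carbinol oxidation levels are adjusted last; H‑5 is traced back to a C5–O–C9 oxygen bridge (a temporary ring); the ring‑fusion bond C1–C5 and the C9–C10 bond are then cut together (retro‑[5+2]) to a 3‑oxidopyrylium tethered to a 1,1‑disubstituted alkene; the pyranone comes from a 2‑furyl carbinol, the furan from a butenolide aldol, the chain from an epoxy alcohol.
- Enabling feature: O–C6–C7=C8(CH3)–C9–O of the seven‑membered ring is a dearomatised 4‑methylfuran (an oxidopyrylium with termini C5 and C9), and the quaternary C1(CH3)–C10 unit is an alkene held at C5 by C4–C3–C2, so one cycloaddition closes both carbocycles.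
- Forward order: chain with the C4 stereocentre → furan → pyranone → cyclopentane and cycloheptene in one step (as an oxabicycle) → reductive opening of the bridge → C9/C6 redox adjustment and esterification.
- Stereochemistry: C4 from Sharpless epoxidation; C1 and C5 from the cycloaddition (tether exo, face chosen by C4, the bridge oxygen marks the place of H‑5); C6 by C4–OH‑directed hydride delivery; C9 by hydride attack anti to the C1 methyl group.

Key step: step 10

Remark: ring compounds carry daucane locants (C1 quaternary ring‑fusion carbon with CH3; C2, C3 cyclopentane CH2; C4 C(O)(i‑Pr); C5 ring‑fusion CH; C6 CH–O(ester); C7=C8(CH3); C9 CH–OH; C10 CH2); α is the face of H‑5 in the target, β the face of the C1 methyl group.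

**Step 1**
Reactants: 1 prop-2-yn-1-ol; 2 isopropylmagnesium chloride
Product: 3 3-methyl-2-methylidenebutan-1-ol
Conditions: i-PrMgCl (3 equiv), CuI (10 mol%), THF, −10 °C → rt; aq. NH4Cl
Reagents that add atoms: none
Why: CuI-catalysed anti-carbomagnesiation of the magnesium alkoxide of propargyl alcohol places the isopropyl group on the internal alkyne carbon through a chelated alkenylmagnesium species, so protonation gives the 2-substituted allylic alcohol; no stereocentre is formed.

**Step 2**
Reactants: 3 3-methyl-2-methylidenebutan-1-ol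
Product: 4 [(2R)-2-(propan-2-yl)oxiran-2-yl]methanol
Conditions: Ti(OiPr)4 (10 mol%), D-(−)-diethyl tartrate (12 mol%), t-BuOOH, 4 Å MS, CH2Cl2, −20 °C
Reagents that add atoms: tert-butyl hydroperoxide, CC(C)(C)OO
Why: Sharpless asymmetric epoxidation of a 2-substituted allylic alcohol, in which the D-(−)-tartrate titanium complex should deliver oxygen to the face giving the (R)-epoxide (the sense by which 2-methylallyl alcohol gives (R)-2-methylglycidol), which sets C4 of the target.

**Step 3**
Reactants: 4 [(2R)-2-(propan-2-yl)oxiran-2-yl]methanol; 5 2-methylallylmagnesium chloride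
Product: 6 (2R)-5-methyl-2-(propan-2-yl)hex-5-ene-1,2-diol
Conditions: 5 (3 equiv), CuI (10 mol%), THF, −40 → 0 °C; aq. NH4Cl
Reagents that add atoms: none
Why: copper-catalysed SN2 opening of the 2,2-disubstituted epoxide by the allylic Grignard reagent occurs at the unsubstituted CH2 terminus, so the quaternary stereocentre is untouched and becomes the tertiary carbinol C4 carrying the C3–C2–C1(CH3)=C10 chain.

**Step 4**
Reactants: 6 (2R)-5-methyl-2-(propan-2-yl)hex-5-ene-1,2-diol
Product: 7 (2R)-5-methyl-2-(propan-2-yl)hex-5-ene-1,2-diol bis(triethylsilyl) ether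
Conditions: Et3SiOTf (2.5 equiv), 2,6-lutidine, CH2Cl2, −78 → 0 °C
Reagents that add atoms: triethylsilyl trifluoromethanesulfonate, CC[Si](CC)(CC)OS(=O)(=O)C(F)(F)F
Why: the silyl triflate silylates both the primary and the hindered tertiary hydroxyl; the tertiary silyl ether later prevents internal ketalisation of the pyranone and trapping of the oxidopyrylium.

**Step 5**
Reactants: 7 (2R)-5-methyl-2-(propan-2-yl)hex-5-ene-1,2-diol bis(triethylsilyl) ether
Product: 8 (2R)-5-methyl-2-(propan-2-yl)-2-(triethylsilyloxy)hex-5-enal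
Conditions: (COCl)2, DMSO, CH2Cl2, −78 → −30 °C; Et3N, −78 °C → rt
Reagents that add atoms: none
Why: Swern oxidation applied directly to the bis-silyl ether, in which the unhindered primary triethylsilyl ether is attacked by the chlorodimethylsulfonium ion and oxidised while the tertiary silyl ether is inert; C4 is quaternary and cannot epimerise.

**Step 6**
Reactants: 9 3-methylfuran-2(5H)-one
Product: 10 tert-butyldimethyl[(3-methylfuran-2-yl)oxy]silane
Conditions: t-BuMe2SiOTf, Et3N, CH2Cl2, 0 °C
Reagents that add atoms: tert-butyldimethylsilyl trifluoromethanesulfonate, CC(C)(C)[Si](C)(C)OS(=O)(=O)C(F)(F)F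
Why: soft enolisation and O-silylation of the butenolide gives a 2-silyloxyfuran that is nucleophilic at C5 only, which fixes the later 2,4-substitution of the furan (direct metalation of 3-methylfuran would not be regioselective).

**Step 7**
Reactants: 8 (2R)-5-methyl-2-(propan-2-yl)-2-(triethylsilyloxy)hex-5-enal; 10 tert-butyldimethyl[(3-methylfuran-2-yl)oxy]silane
Product: 11 5-[(2R)-1-hydroxy-5-methyl-2-(propan-2-yl)-2-(triethylsilyloxy)hex-5-en-1-yl]-3-methylfuran-2(5H)-one (diastereomer mixture at the carbinol carbon and at lactone C5)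
Conditions: BF3·OEt2, CH2Cl2, −78 °C; aq. NaHCO3
Reagents that add atoms: none
Why: vinylogous Mukaiyama aldol addition through the γ-position (C5) of the silyloxyfuran to the BF3-activated aldehyde; the two new stereocentres form as a mixture that does not matter because both become sp2 carbons (furan C2, pyrylium carbon) later.

**Step 8**
Reactants: 11 5-[(2R)-1-hydroxy-5-methyl-2-(propan-2-yl)-2-(triethylsilyloxy)hex-5-en-1-yl]-3-methylfuran-2(5H)-one
Product: 13 (2R)-5-methyl-1-(4-methylfuran-2-yl)-2-(propan-2-yl)-2-(triethylsilyloxy)hex-5-en-1-ol (both C1 epimers), via lactol 12 (not isolated)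
Conditions: i-Bu2AlH (3 equiv), CH2Cl2, −78 °C; then aq. citric acid, THF, rt
Reagents that add atoms: none
Why: reduction of the butenolide to the 2,5-dihydrofuran-2-ol and acid-induced loss of water aromatises it to the 2,4-disubstituted furan, while the tertiary silyl ether and the terminal alkene are unaffected.

**Step 9**
Reactants: 13 (2R)-5-methyl-1-(4-methylfuran-2-yl)-2-(propan-2-yl)-2-(triethylsilyloxy)hex-5-en-1-ol
Product: 14 6-hydroxy-5-methyl-2-[(3R)-2,6-dimethyl-3-(triethylsilyloxy)hept-6-en-3-yl]-2H-pyran-3(6H)-one (mixture at C2 and C6 of the pyranone)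
Conditions: VO(acac)2 (5 mol%), t-BuOOH, CH2Cl2, 0 °C → rt
Reagents that add atoms: tert-butyl hydroperoxide, CC(C)(C)OO
Why: Achmatowicz rearrangement, in which hydroxyl-directed oxidation of the furan and ring closure by the furfuryl oxygen give the pyranone; this oxidant leaves the isolated 1,1-disubstituted alkene alone, and the two ring stereocentres are erased in step 10.

**Step 10**
Reactants: 14 6-hydroxy-5-methyl-2-[(3R)-2,6-dimethyl-3-(triethylsilyloxy)hept-6-en-3-yl]-2H-pyran-3(6H)-one
Product: 17 5α,9α-epoxy-4β-(triethylsilyloxy)dauc-7-en-6-one, via pyranyl mesylate 15 (not isolated), via oxidopyrylium 16 (not isolated)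
Conditions: MsCl, i-Pr2NEt, MeCN (0.01 M), 0 °C → 60 °C
Reagents that add atoms: methanesulfonyl chloride, CS(=O)(=O)Cl (its atoms are carried only by intermediate 15)
Why: The lactol is mesylated, the amine removes the proton at C5 (α to the ketone) and mesylate leaves to give 3-oxidopyrylium 16, whose termini C5 and C9 add suprafacially across the tethered alkene to form the C5–C1 and C9–C10 bonds. The closest known reaction type is the intramolecular oxidopyrylium–alkene [5+2] cycloaddition with a three-atom tether on the carbon next to the oxido group. The cyclopentane is closed by the C1–C5 bond in an exo sense with the C2–C3–C4 tether on the side of the ring oxygen, and the seven-membered carbocycle is closed in the same event by the C9–C10 bond as an 8-oxabicyclo[3.2.1]oct-3-en-2-one. Because the short tether can only span the bridgehead and the exo position of the two-carbon bridge, the C1 methyl group is forced endo, so C1, C5 and C9 emerge in one relative configuration (C1–CH3 anti to the C5–O bond, which is the trans ring fusion once O is replaced by H), and their absolute sense is set by C4, whose isopropyl group turns away from the oxido oxygen while the smaller silyloxy oxygen sits next to it (A(1,3) strain), so the alkene adds to the pyrylium face that places C4–O cis to the C1 methyl group. The step needs π-facial selectivity and intramolecular capture ahead of ylide dimerisation; the first is secured by the fully substituted C4 stereocentre next to the pyrylium, the second by high dilution and the five-membered-ring tether, and the regiochemistry is fixed by the tether.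

**Step 11**
Reactants: 17 5α,9α-epoxy-4β-(triethylsilyloxy)dauc-7-en-6-one
Product: 18 5α,9α-epoxy-4β-hydroxydauc-7-en-6-one
Conditions: Bu4NF, THF, 0 °C → rt
Reagents that add atoms: none
Why: fluoride cleaves the tertiary silyl ether at a stage where the ketone cannot enolise toward the bridgehead C5, so retro-aldol cleavage of the liberated β-hydroxy ketone is not possible.

**Step 12**
Reactants: 18 5α,9α-epoxy-4β-hydroxydauc-7-en-6-one
Product: 19 4β,9α-dihydroxy-5αH-dauc-7-en-6-one
Conditions: SmI2 (2.2 equiv), THF, −78 °C; sat. aq. NH4Cl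
Reagents that add atoms: none
Why: SmI2 reductive cleavage of an α-alkoxy ketone, in which the ketyl expels the C5 oxygen (C5–O bond aligned with the enone π system), a second electron gives the samarium enolate and C9 keeps the oxygen as a hydroxyl; protonation at C5, followed if needed by equilibration with a trace of DBU, should give the trans-fused ketone with H-5 anti to the C1 methyl group, the epimer in which C6 avoids the C4 isopropyl group.

**Step 13**
Reactants: 19 4β,9α-dihydroxy-5αH-dauc-7-en-6-one
Product: 20 4β-hydroxy-5αH-dauc-7-ene-6,9-dione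
Conditions: Dess–Martin periodinane, NaHCO3, CH2Cl2, 0 °C → rt
Reagents that add atoms: none
Why: oxidation of the allylic C9 alcohol to the ene-1,4-dione removes the C9 configuration, which the cycloaddition sets syn to the tether and therefore opposite to that of the target, while the tertiary alcohol is inert.

**Step 14**
Reactants: 20 4β-hydroxy-5αH-dauc-7-ene-6,9-dione
Product: 21 4β,6α-dihydroxy-5αH-dauc-7-en-9-one
Conditions: Me4NBH(OAc)3, MeCN/AcOH (1:1), −30 → 0 °C
Reagents that add atoms: none
Why: Evans–Saksena hydroxyl-directed reduction, in which the C4 hydroxyl binds boron and delivers hydride to the β face of the C6 carbonyl (the face of C4–OH and C1–CH3) to give the equatorial 6α alcohol, whereas the C9 ketone has no hydroxyl within reach and is not reduced by this weak hydride.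

**Step 15**
Reactants: 21 4β,6α-dihydroxy-5αH-dauc-7-en-9-one; 22 4-methoxybenzoyl chloride
Product: 23 4β-hydroxy-9-oxo-5αH-dauc-7-en-6α-yl 4-methoxybenzoate
Conditions: DMAP (cat.), pyridine, CH2Cl2, 0 °C → rt
Reagents that add atoms: none
Why: DMAP-catalysed acylation of the only secondary hydroxyl; the tertiary C4 hydroxyl does not react and the C9 ketone serves as the protecting group of the C9 oxygen.

**Step 16**
Reactants: 23 4β-hydroxy-9-oxo-5αH-dauc-7-en-6α-yl 4-methoxybenzoate
Product: 24 [(3R,3aS,4S,7R,8aR)-3,7-dihydroxy-6,8a-dimethyl-3-(propan-2-yl)-1,2,3,3a,4,7,8,8a-octahydroazulen-4-yl] 4-methoxybenzoate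
Conditions: NaBH4, CeCl3·7H2O, MeOH, −78 °C
Reagents that add atoms: none
Why: Luche 1,2-reduction of the enone, in which hydride should attack C9 from the α face, anti to the axial C1 methyl group that stands 1,3 to the carbonyl, to give the 9β alcohol; the aryl ester and the trisubstituted alkene are not reduced under these conditions.

**Compound list**

1 | prop-2-yn-1-ol | C#CCO | starting material
2 | isopropylmagnesium chloride | CC(C)[Mg]Cl | starting material
3 | 3-methyl-2-methylidenebutan-1-ol | C=C(CO)C(C)C | intermediate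
4 | [(2R)-2-(propan-2-yl)oxiran-2-yl]methanol | OC[C@]1(C(C)C)CO1 | intermediate
5 | 2-methylallylmagnesium chloride | C=C(C)C[Mg]Cl | starting material
6 | (2R)-5-methyl-2-(propan-2-yl)hex-5-ene-1,2-diol | C=C(C)CC[C@@](O)(C(C)C)CO | intermediate
7 | (2R)-5-methyl-2-(propan-2-yl)hex-5-ene-1,2-diol bis(triethylsilyl) ether | C=C(C)CC[C@@](O[Si](CC)(CC)CC)(C(C)C)CO[Si](CC)(CC)CC | intermediate
8 | (2R)-5-methyl-2-(propan-2-yl)-2-(triethylsilyloxy)hex-5-enal | C=C(C)CC[C@@](O[Si](CC)(CC)CC)(C(C)C)C=O | intermediate
9 | 3-methylfuran-2(5H)-one | CC1=CCOC1=O | starting material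
10 | tert-butyldimethyl[(3-methylfuran-2-yl)oxy]silane | Cc1ccoc1O[Si](C)(C)C(C)(C)C | intermediate
11 | 5-[(2R)-1-hydroxy-5-methyl-2-(propan-2-yl)-2-(triethylsilyloxy)hex-5-en-1-yl]-3-methylfuran-2(5H)-one (diastereomer mixture) | C=C(C)CC[C@@](O[Si](CC)(CC)CC)(C(C)C)C(O)C1C=C(C)C(=O)O1 | intermediate
12 | 5-[(2R)-1-hydroxy-5-methyl-2-(propan-2-yl)-2-(triethylsilyloxy)hex-5-en-1-yl]-3-methyl-2,5-dihydrofuran-2-ol (lactol, not isolated) | C=C(C)CC[C@@](O[Si](CC)(CC)CC)(C(C)C)C(O)C1C=C(C)C(O)O1 | intermediate
13 | (2R)-5-methyl-1-(4-methylfuran-2-yl)-2-(propan-2-yl)-2-(triethylsilyloxy)hex-5-en-1-ol (both C1 epimers) | C=C(C)CC[C@@](O[Si](CC)(CC)CC)(C(C)C)C(O)c1cc(C)co1 | intermediate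
14 | 6-hydroxy-5-methyl-2-[(3R)-2,6-dimethyl-3-(triethylsilyloxy)hept-6-en-3-yl]-2H-pyran-3(6H)-one | C=C(C)CC[C@@](O[Si](CC)(CC)CC)(C(C)C)C1OC(O)C(C)=CC1=O | intermediate
15 | 6-O-methanesulfonate of 14 (pyranyl mesylate, not isolated) | C=C(C)CC[C@@](O[Si](CC)(CC)CC)(C(C)C)C1OC(OS(C)(=O)=O)C(C)=CC1=O | intermediate
16 | 5-methyl-2-[(3R)-2,6-dimethyl-3-(triethylsilyloxy)hept-6-en-3-yl]pyrylium-3-olate (oxidopyrylium, not isolated) | C=C(C)CC[C@@](O[Si](CC)(CC)CC)(C(C)C)c1[o+]cc(C)cc1[O-] | intermediate
17 | 5α,9α-epoxy-4β-(triethylsilyloxy)dauc-7-en-6-one (oxygen bridge C5–O–C9) | O=C1C=C(C)[C@@H]2C[C@@]3(C)CC[C@@](O[Si](CC)(CC)CC)(C(C)C)[C@]13O2 | intermediate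
18 | 5α,9α-epoxy-4β-hydroxydauc-7-en-6-one | O=C1C=C(C)[C@@H]2C[C@@]3(C)CC[C@@](O)(C(C)C)[C@]13O2 | intermediate
19 | 4β,9α-dihydroxy-5αH-dauc-7-en-6-one | O=C2C=C(C)[C@@H](O)C[C@@]3(C)CC[C@@](O)(C(C)C)[C@H]23 | intermediate
20 | 4β-hydroxy-5αH-dauc-7-ene-6,9-dione | O=C2C=C(C)C(=O)C[C@@]3(C)CC[C@@](O)(C(C)C)[C@H]23 | intermediate
21 | 4β,6α-dihydroxy-5αH-dauc-7-en-9-one | O[C@H]2C=C(C)C(=O)C[C@@]3(C)CC[C@@](O)(C(C)C)[C@H]23 | intermediate
22 | 4-methoxybenzoyl chloride | COc1ccc(C(=O)Cl)cc1 | starting material
23 | 4β-hydroxy-9-oxo-5αH-dauc-7-en-6α-yl 4-methoxybenzoate | COc1ccc(C(=O)O[C@H]2C=C(C)C(=O)C[C@@]3(C)CC[C@@](O)(C(C)C)[C@H]23)cc1 | intermediate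
24 | [(3R,3aS,4S,7R,8aR)-3,7-dihydroxy-6,8a-dimethyl-3-(propan-2-yl)-1,2,3,3a,4,7,8,8a-octahydroazulen-4-yl] 4-methoxybenzoate (4β,9β-dihydroxy-5αH-dauc-7-en-6α-yl 4-methoxybenzoate) | COc1ccc(C(=O)O[C@H]2C=C(C)[C@H](O)C[C@@]3(C)CC[C@@](O)(C(C)C)[C@H]23)cc1 | target

**Count and risks**

Total steps: 16. Longest linear sequence: 15 (steps 1–5 and 7–16; step 6 prepares the silyloxyfuran separately).

Steps most likely to fail:

1. Step 12. Electron transfer to the enone may expel the vinylogous C9–O bond instead of the C5–O bond, or reduce the enone further; protonation at C5 may also occur from the β face. Fallback (sets out from 18, returns at 20): the enone is first hydrogenated (H2, 10% Pd/C, EtOAc) to the saturated bridged ketone 5α,9α-epoxy-4β-hydroxydaucan-6-one F1, which has only one cleavable C–O bond. SmI2 in THF/MeOH at −78 °C then gives 4β,9α-dihydroxy-5αH-daucan-6-one F2. Dess–Martin oxidation gives the 1,4-diketone 4β-hydroxy-5αH-daucane-6,9-dione F3. Dehydrogenation with IBX (DMSO, 65 °C) gives 20; only C7–C8 can be desaturated because C5 and C10 are flanked by the fully substituted C4 and C1.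

2. Step 10. The C4 stereocentre may discriminate the two pyrylium faces poorly when both the silyloxy and the isopropyl group are large, and the ylide may dimerise if addition to the unactivated alkene is slow. Fallback (sets out from 13, returns at 18): steric rotamer control is replaced by an internal hydrogen bond and the silyl group is taken out of the sequence. Bu4NF gives the free diol (2R)-5-methyl-1-(4-methylfuran-2-yl)-2-(propan-2-yl)hex-5-ene-1,2-diol F4. Buffered Achmatowicz oxidation gives 6-hydroxy-2-[(3R)-3-hydroxy-2,6-dimethylhept-6-en-3-yl]-5-methyl-2H-pyran-3(6H)-one F5. MsCl/i-Pr2NEt gives its mesylate F6 and then the oxidopyrylium 2-[(3R)-3-hydroxy-2,6-dimethylhept-6-en-3-yl]-5-methylpyrylium-3-olate F7, in which an O–H···O bond from the C4 hydroxyl to the oxido oxygen locks the C4–C5 rotamer with the isopropyl group outside. Cycloaddition then gives 18 directly. The price is possible internal ketalisation of F5 by the free carbinol, hence the buffered oxidation.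

3. Step 16. Hydride may be delivered to the β face of the C9 carbonyl and give the 9α epimer. Fallback (sets out from 19, returns at 24): the C9 configuration is corrected by stereospecific inversion instead of reduction. Mitsunobu reaction of 19 with chloroacetic acid (PPh3, DIAD, THF, 0 °C) gives 9β-chloroacetoxy-4β-hydroxy-5αH-dauc-7-en-6-one F8. Directed reduction with Me4NBH(OAc)3 gives 9β-chloroacetoxy-5αH-dauc-7-ene-4β,6α-diol F9. Acylation with 22 (DMAP, pyridine) gives 9β-chloroacetoxy-4β-hydroxy-5αH-dauc-7-en-6α-yl 4-methoxybenzoate F10. Thiourea and NaHCO3 in EtOH at 50 °C remove the chloroacetate selectively to give 24.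

**Further compounds**

F1 | step 12 | 5α,9α-epoxy-4β-hydroxydaucan-6-one (C8 epimers) | O=C1CC(C)[C@@H]2C[C@@]3(C)CC[C@@](O)(C(C)C)[C@]13O2
F2 | step 12 | 4β,9α-dihydroxy-5αH-daucan-6-one | O=C2CC(C)[C@@H](O)C[C@@]3(C)CC[C@@](O)(C(C)C)[C@H]23
F3 | step 12 | 4β-hydroxy-5αH-daucane-6,9-dione | O=C2CC(C)C(=O)C[C@@]3(C)CC[C@@](O)(C(C)C)[C@H]23
F4 | step 10 | (2R)-5-methyl-1-(4-methylfuran-2-yl)-2-(propan-2-yl)hex-5-ene-1,2-diol | C=C(C)CC[C@@](O)(C(C)C)C(O)c1cc(C)co1
F5 | step 10 | 6-hydroxy-2-[(3R)-3-hydroxy-2,6-dimethylhept-6-en-3-yl]-5-methyl-2H-pyran-3(6H)-one | C=C(C)CC[C@@](O)(C(C)C)C1OC(O)C(C)=CC1=O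
F6 | step 10 | 6-O-methanesulfonate of F5 | C=C(C)CC[C@@](O)(C(C)C)C1OC(OS(C)(=O)=O)C(C)=CC1=O
F7 | step 10 | 2-[(3R)-3-hydroxy-2,6-dimethylhept-6-en-3-yl]-5-methylpyrylium-3-olate | C=C(C)CC[C@@](O)(C(C)C)c1[o+]cc(C)cc1[O-]
F8 | step 16 | 9β-chloroacetoxy-4β-hydroxy-5αH-dauc-7-en-6-one | O=C2C=C(C)[C@H](OC(=O)CCl)C[C@@]3(C)CC[C@@](O)(C(C)C)[C@H]23
F9 | step 16 | 9β-chloroacetoxy-5αH-dauc-7-ene-4β,6α-diol | O[C@H]2C=C(C)[C@H](OC(=O)CCl)C[C@@]3(C)CC[C@@](O)(C(C)C)[C@H]23
F10 | step 16 | 9β-chloroacetoxy-4β-hydroxy-5αH-dauc-7-en-6α-yl 4-methoxybenzoate | COc1ccc(C(=O)O[C@H]2C=C(C)[C@H](OC(=O)CCl)C[C@@]3(C)CC[C@@](O)(C(C)C)[C@H]23)cc1
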